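Time is what this flask is about: Z goes in by portions under G, and I want to know where the charge sits at 3.0 h.

| setting | Monday's | Wednesday's | flask |
|---|---|---|---|
| Z | 3 M (in portions, 4) | 3 M (in portions, 4) | 3.0 M (in portions, 4) |
| G | 33 mM | 16 mM | 33 mM |
| remark | the very flask that is asked about, followed so far; portions every 50 min | run made earlier; portions every 50 min | the portions of Z follow each other after 50 min, the first at the start |
| time |  |  | 3.0 h |

| run | time / min | J / % | Q / % | L / % | Z / % |
|---|---|---|---|---|---|
| Monday's | 25.0 | 0 | 8.1 | 0.1 | 17.5 |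
| Monday's | 50.0 | 0.3 | 13.1 | 0.7 | 12.2 |
| Monday's | 60.0 | 0.5 | 16.1 | 0 | 31.8 |
| Monday's | 90.0 | 0 | 27.0 | 1.4 | 22.2 |
| Wednesday's | 30.0 | 0 | 4.1 | 0.1 | 19.4 |
| Wednesday's | 60.0 | 0 | 10.0 | 0.3 | 40.0 |
| Wednesday's | 90.0 | 0 | 16.4 | 0.4 | 33.4 |
| Wednesday's | 120 | 0.7 | 23.8 | 0 | 51.0 |

(scatter of a reading: 0.5 percentage points)

- the species in which most of what was charged as Z, at 3.0 h sits (J / L / Q / Z)
- the largest share itself, whichever of these holds it, in percent of the Z charged

- a reading at the moment of an addition is taken just before it
- percentages count the whole charge, also what has not yet gone in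

In Monday's first 25.0 min, with a quarter of the charge in, Z reads 17.5% and Q 8.1%, while L reads 0.1% and J 0%. So Z is turning into Q from the start, and at this reading L and J lie within the scatter of nil.

In the middle of Monday's run no addition falls between 60.0 min and 90.0 min, so Z simply decays there. Those two readings give 0.0120 min⁻¹ for kz, the pseudo-first-order constant, the fraction of the free Z lost per minute. Wednesday's flask, with 16 mM of G, reads 0.00601 min⁻¹ from 60.0 min to 90.0 min. That is 0.501 of Monday's constant, against 0.485 for the charged c(G), so I let kz go with the charged c(G).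

Then each portion fades by itself, and the part of the charge still Z is the mean of exp(−kz·age) over the 4 portions. At 3.0 h the oldest is 180 min old, the youngest 30.0 min. The sum gives 35.2%. In my sum the youngest portion makes up half of that Z. I give the rest, 64.8%, to Q.

The forecast says Q at 62%, less than my figure, its ground being a constant that sags as Z rises, “which suggests mild saturation”.

The flask gives Q at 63.2%, with Z at 36.3%. Both forecast answers stand, and my Z lies 1.1 percentage points low.

    Z + G → L (k = 0.0153 M⁻¹ s⁻¹)
    L ⇌ J (K = 3.90, k = 0.0350 s⁻¹)
    J ⇌ G + Q (K = 17.5 M, k = 0.0289 s⁻¹)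
    2 G ⇌ D, settled at all times (K = 15.1 M⁻¹)

Part of this flask's shortfall of Q at 3.0 h comes from the portions and the time given, acting together. Charged at once, this flask ends with 83.6% Q, where kz in the same sum says 88.5%, and left ten times as long it reaches 99.9%. The neighbour flask with 0.013 M of G has kz scaled to 0.00472 min⁻¹. The sum then leaves 63.1% of Z, and that flask holds 65.9%.

The readings are calculated from invented constants; noise was put on by code.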